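**Retrosynthetic overview**
1. The hydroperoxide is unmasked last from a peroxyketal; the (E,E)-diene comes from a Stille coupling of ring A iodoalkene 23 with peroxide-bearing alkenylstannane 27.
2. The C1 carbinol with its CH2OAc arm comes from face-selective dihydroxylation of an exocyclic methylidene; the C3′=C4′ enone comes from dehydrogenation of the ring B ketone.
3. Key disconnection: the C1–C2 bond of ring A and the C1′–C5′ bond of ring B are made in one gold-catalysed 1,6-enyne cyclisation/semipinacol shift, so rings A and B form together and ring B grows out of a 2-methylcyclobutanol (itself made by expansion of a cyclopropanol).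
4. Enabling feature: in ring B, C1′ lies between the carbonyl carbon C2′ and the methyl-bearing C5′ and is bonded to ring A carbon C2, which is vicinal to the oxygenated quaternary C1. Hence C2′/C3′/C4′/C5′ can be a 1-alkenyl-2-methylcyclobutanol, C2=C1′ its (E)-alkene, and C1 plus the CH2O carbon a terminal alkyne three atoms away.
5. The enyne comes from cross-metathesis of vinylcyclobutanol 15 (from methyl (R)-lactate) with iodo-dienyne 10 (Evans alkylation, alkyne homologation, carboalumination).

Key step: step 12

Remark on the chemistry: the SMILES places the C5′ methyl and ring A cis on the cyclopentenone, and C1′ is α to the ketone; the route therefore sets C1′ by a stereospecific 1,2-shift and uses no equilibrating base afterwards.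
Locants used: ring A = C1 (carbinol carbon), C2 (bears ring B), C3, C4 (bears the side chain), C5; ring B = C1′ (bonded to C2), C2′ (C=O), C3′=C4′, C5′ (CHMe).

**Route**

Step 1
Reactants: 1 (R)-4-benzyloxazolidin-2-one; 2 pent-4-enoyl chloride
Product: 3 (R)-4-benzyl-3-(pent-4-enoyl)oxazolidin-2-one
Conditions: n-BuLi, THF, −78 °C; then 2, −78 to 0 °C
Reagents that add atoms: none
Why: N-acylation of the lithiated oxazolidinone with an acid chloride is the standard entry to Evans imides; no stereocentre is formed.

Step 2
Reactants: 3; 4 (3-bromoprop-1-yn-1-yl)triisopropylsilane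
Product: 5 (R)-4-benzyl-3-[(S)-2-[3-(triisopropylsilyl)prop-2-yn-1-yl]pent-4-enoyl]oxazolidin-2-one
Conditions: NaN(SiMe3)2, THF, −78 °C; then 4, −78 to −40 °C
Reagents that add atoms: none
Why: Evans asymmetric alkylation: the chelated (Z)-sodium enolate is attacked by the reactive propargylic bromide on the face opposite the benzyl group, which sets the future C4 as (S).

Step 3
Reactants: 5
Product: 6 (S)-2-(prop-2-en-1-yl)-5-(triisopropylsilyl)pent-4-yn-1-ol
Conditions: LiBH4, H2O (1 equiv), Et2O, 0 °C
Reagents that add atoms: none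
Why: Reductive cleavage of the imide with LiBH4 should give the primary alcohol without touching the silylalkyne, the alkene or the α-stereocentre, and releases the auxiliary.

Step 4
Reactants: 6
Product: 7 (S)-2-(prop-2-en-1-yl)-5-(triisopropylsilyl)pent-4-ynal
Conditions: Dess–Martin periodinane, NaHCO3, CH2Cl2, 0 °C to rt
Reagents that add atoms: none
Why: Dess–Martin oxidation is neutral enough to give the α-branched aldehyde without epimerisation.

Step 5
Reactants: 7
Product: 8 (S)-(4-ethynylhept-6-en-1-yn-1-yl)triisopropylsilane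
Conditions: dimethyl (1-diazo-2-oxopropyl)phosphonate, K2CO3, MeOH, 0 °C to rt
Reagents that add atoms: dimethyl (1-diazo-2-oxopropyl)phosphonate CC(=O)C(=[N+]=[N-])P(=O)(OC)OC
Why: Ohira–Bestmann (Seyferth–Gilbert) homologation converts the aldehyde into the terminal alkyne under mild carbonate conditions that the triisopropylsilyl alkyne survives and that rarely epimerise α-alkyl aldehydes.

Step 6
Reactants: 8
Product: 10 (S,E)-[4-(1-iodoprop-1-en-2-yl)hept-6-en-1-yn-1-yl]triisopropylsilane, via alkenylalane 9 (not isolated)
Conditions: Me3Al, Cp2ZrCl2 (0.3 equiv), CH2Cl2, 0 °C to rt; then I2, THF, −30 to 0 °C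
Reagents that add atoms: trimethylaluminium C[Al](C)C; iodine II
Why: Zirconium-catalysed carboalumination (Negishi) adds methyl and aluminium syn across the terminal alkyne with methyl at the internal carbon, and iodinolysis with retention should give the (E)-iodoalkene; the bulky silylalkyne and the monosubstituted alkene react much more slowly.

Step 7
Reactants: 11 methyl (R)-lactate
Product: 12 (R)-1-(1-hydroxyethyl)cyclopropan-1-ol
Conditions: EtMgBr (3.5 equiv), Ti(OiPr)4 (0.5 equiv), THF, 0 °C to rt
Reagents that add atoms: ethylmagnesium bromide CC[Mg]Br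
Why: Kulinkovich cyclopropanation: the titanacyclopropane made from EtMgBr acts as a 1,2-dicarbanion on the ester while the lactate hydroxyl is carried as its magnesium alkoxide, and the carbinol stereocentre is not involved.

Step 8
Reactants: 12
Product: 14 (R)-2-methylcyclobutan-1-one, via mesylate 13 (not isolated)
Conditions: MsCl, pyridine, CH2Cl2, 0 °C to rt; used as a solution because of its volatility
Reagents that add atoms: none
Why: Selective mesylation of the secondary hydroxyl is followed by a pinacol-type 1,2-shift of a cyclopropane bond anti to the leaving group (cyclopropylcarbinyl ring expansion), so the methyl-bearing carbon is inverted and the (R)-lactate should give the (R)-cyclobutanone.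

Step 9
Reactants: 14
Product: 15 (1R,2R)-1-ethenyl-2-methylcyclobutan-1-ol (hydroxyl cis, vinyl trans to methyl)
Conditions: CH2=CHMgBr, CeCl3, THF, −78 °C
Reagents that add atoms: vinylmagnesium bromide C=C[Mg]Br
Why: Organocerium-mediated 1,2-addition avoids enolisation of the configurationally labile ketone and occurs anti to the adjacent methyl group, which puts hydroxyl cis and vinyl trans to methyl.

Step 10
Reactants: 10; 15 (3 equiv)
Product: 16 (1S,2R)-1-[(1E,4S)-4-[(E)-1-iodoprop-1-en-2-yl]-7-(triisopropylsilyl)hept-1-en-6-yn-1-yl]-2-methylcyclobutan-1-ol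
Conditions: second-generation Hoveyda–Grubbs catalyst (5 mol %), CH2Cl2, 40 °C
Reagents that add atoms: none
Why: Olefin cross-metathesis between a readily reacting terminal alkene and a hindered tertiary allylic alcohol that cannot homodimerise is selective and should give the (E)-alkene because of the quaternary allylic carbon; the iodoalkene and the bulky silylalkyne are spectators.

Step 11
Reactants: 16
Product: 17 (1S,2R)-1-[(1E,4S)-4-[(E)-1-iodoprop-1-en-2-yl]hept-1-en-6-yn-1-yl]-2-methylcyclobutan-1-ol
Conditions: Bu4NF, THF, 0 °C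
Reagents that add atoms: none
Why: Fluoride cleaves the alkynyl C–Si bond selectively and leaves the iodoalkene and the tertiary cyclobutanol untouched.

Step 12
Reactants: 17
Product: 18 (2S,3R)-2-[(1S,4S)-4-[(E)-1-iodoprop-1-en-2-yl]-2-methylidenecyclopentyl]-3-methylcyclopentan-1-one
Conditions: [(t-Bu)2(2-biphenylyl)P]Au(NCMe)SbF6 (3 mol %), CH2Cl2, −20 to 0 °C
Reagents that add atoms: none
Why: The cationic gold centre activates the terminal alkyne, ring A carbon C2 of the (E)-alkene attacks its internal carbon C1 anti to gold, and the positive charge developing at C1′ is discharged in the same event by 1,2-shift of the CHMe carbon of the cyclobutanol (strain release, oxygen lone-pair push), after which the hydroxyl proton protodeaurates the exocyclic alkenylgold to the methylidene; the closest known reaction type is the gold-catalysed enyne carbocyclisation terminated by a pinacol-type shift of a cycloalkanol (ring-expanding cycloisomerisation). Ring A closes in the 5-exo-dig mode (C1–C2 bond), and ring B arises by one-carbon expansion of the four-membered ring, C1′ being inserted between the carbinol carbon (which becomes C2′=O) and C5′. C2 and C1′ are fixed relative to each other by stereospecific anti addition across the (E)-alkene, C5′ migrates with retention so that its methyl ends cis to ring A, and the cis C2/C4 relationship follows from a chair-like transition state with the C4 substituent and the alkenyl group pseudo-equatorial. The cyclobutanol stereocentre reinforces this face, because in the reactive rotamer the C–O bond lies inside (near the alkene) and the migrating C–CHMe bond anti to the incoming alkyne, which is the matched arrangement for the (1S,2R) carbinol. The step needs 5-exo over 6-endo closure (terminal alkyne, phosphine–gold catalyst), migration of the CHMe rather than the CH2 carbon (higher migratory aptitude of the more substituted carbon, which is also the one held anti) and no participation of the iodoalkene (deactivated by iodine).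

Step 13
Reactants: 18
Product: 21 (4R,5S)-5-[(1S,4S)-4-[(E)-1-iodoprop-1-en-2-yl]-2-methylidenecyclopentyl]-4-methylcyclopent-2-en-1-one, via lithium enolate 19 (not isolated), via sulfilimine adduct 20 (not isolated)
Conditions: LiN(i-Pr)2 (1.1 equiv), THF, −78 °C; then PhS(Cl)=N-t-Bu, −78 °C
Reagents that add atoms: none
Why: Kinetic deprotonation with LiN(i-Pr)2 occurs at the unhindered C3′ methylene rather than at the tertiary C1′–H, and the enolate is dehydrogenated in one pot by N-tert-butylbenzenesulfinimidoyl chloride (Mukaiyama dehydrogenation: α-sulfenylation, then syn elimination at low temperature), so C1′ should not be epimerised.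

Step 14
Reactants: 21
Product: 22 (4R,5S)-5-[(1S,2R,4S)-2-hydroxy-2-(hydroxymethyl)-4-[(E)-1-iodoprop-1-en-2-yl]cyclopentyl]-4-methylcyclopent-2-en-1-one
Conditions: OsO4 (2 mol %), N-methylmorpholine N-oxide, acetone/H2O, 0 °C
Reagents that add atoms: osmium tetroxide O=[Os](=O)(=O)=O (transfers both oxygens); N-methylmorpholine N-oxide C[N+]1([O-])CCOCC1 and water O (terminal oxygen sources)
Why: Catalytic osmium tetroxide dihydroxylation (Upjohn) takes the electron-rich 1,1-disubstituted alkene in preference to the enone and the iodoalkene and attacks the face anti to the ring B substituent at C2 and the C4 substituent, which sets C1 with hydroxyl trans to ring B.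

Step 15
Reactants: 22
Product: 23 [(1R,2S,4S)-1-hydroxy-4-[(E)-1-iodoprop-1-en-2-yl]-2-[(1S,5R)-5-methyl-2-oxocyclopent-3-en-1-yl]cyclopentyl]methyl acetate
Conditions: Ac2O, pyridine, CH2Cl2, 0 °C
Reagents that add atoms: acetic anhydride CC(=O)OC(C)=O
Why: Acetylation with Ac2O/pyridine is selective for the primary over the tertiary hydroxyl and is too weakly basic to epimerise C1′.

Step 16
Reactants: 24 2-methylbut-3-yn-2-ol
Product: 25 2-methylbut-3-yn-2-yl hydroperoxide
Conditions: 50% aq. H2O2, H2SO4 (cat.), 0 °C to rt
Reagents that add atoms: hydrogen peroxide OO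
Why: Acid-catalysed perhydrolysis of a tertiary propargylic alcohol proceeds through the propargylic cation, which hydrogen peroxide captures at the tertiary carbon.

Step 17
Reactants: 25
Product: 26 3-[(2-methoxypropan-2-yl)peroxy]-3-methylbut-1-yne
Conditions: 2-methoxypropene, pyridinium p-toluenesulfonate (cat.), CH2Cl2, 0 °C
Reagents that add atoms: 2-methoxypropene COC(C)=C
Why: Acid-catalysed addition of the hydroperoxide to the enol ether gives the peroxyketal, a protected hydroperoxide that tolerates base, tin and palladium reagents.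

Step 18
Reactants: 26
Product: 27 (E)-tributyl[3-[(2-methoxypropan-2-yl)peroxy]-3-methylbut-1-en-1-yl]stannane
Conditions: Bu3SnH, PdCl2(PPh3)2 (2 mol %), THF, 0 °C
Reagents that add atoms: tributyltin hydride CCCC[SnH](CCCC)CCCC
Why: Palladium-catalysed syn hydrostannation places tin at the terminal carbon because of the quaternary propargylic centre and should give the (E)-alkenylstannane under non-radical conditions that leave the dialkyl peroxide intact.

Step 19
Reactants: 23; 27
Product: 28 [(1R,2S,4S)-1-hydroxy-4-[(2E,4E)-6-[(2-methoxypropan-2-yl)peroxy]-6-methylhepta-2,4-dien-2-yl]-2-[(1S,5R)-5-methyl-2-oxocyclopent-3-en-1-yl]cyclopentyl]methyl acetate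
Conditions: Pd2(dba)3 (5 mol %), AsPh3, N-methylpyrrolidinone, rt, dark
Reagents that add atoms: none
Why: Stille coupling of an alkenyl iodide with an alkenylstannane proceeds with retention at both partners under neutral conditions at room temperature, which the peroxyketal, the tertiary alcohol and the base-sensitive cis-cyclopentenone should survive.

Step 20
Reactants: 28
Product: 29 [(1R,2S,4S)-1-hydroxy-4-[(2E,4E)-6-hydroperoxy-6-methylhepta-2,4-dien-2-yl]-2-[(1S,5R)-5-methyl-2-oxocyclopent-3-en-1-yl]cyclopentyl]methyl acetate (CNP0204569.2)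
Conditions: AcOH/THF/H2O (4:2:1), rt
Reagents that add atoms: none
Why: Mild aqueous acid hydrolyses the peroxyketal to the free hydroperoxide without ionising the tertiary allylic C–O bond or cleaving the acetate.

**Compound list**
1 | (R)-4-benzyloxazolidin-2-one | O=C1N[C@H](Cc2ccccc2)CO1 | starting material
2 | pent-4-enoyl chloride | C=CCCC(=O)Cl | starting material
3 | (R)-4-benzyl-3-(pent-4-enoyl)oxazolidin-2-one | C=CCCC(=O)N1[C@H](Cc2ccccc2)COC1=O | intermediate
4 | (3-bromoprop-1-yn-1-yl)triisopropylsilane | CC(C)[Si](C#CCBr)(C(C)C)C(C)C | starting material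
5 | (R)-4-benzyl-3-[(S)-2-[3-(triisopropylsilyl)prop-2-yn-1-yl]pent-4-enoyl]oxazolidin-2-one | C=CC[C@@H](CC#C[Si](C(C)C)(C(C)C)C(C)C)C(=O)N1[C@H](Cc2ccccc2)COC1=O | intermediate
6 | (S)-2-(prop-2-en-1-yl)-5-(triisopropylsilyl)pent-4-yn-1-ol | C=CC[C@@H](CC#C[Si](C(C)C)(C(C)C)C(C)C)CO | intermediate
7 | (S)-2-(prop-2-en-1-yl)-5-(triisopropylsilyl)pent-4-ynal | C=CC[C@@H](CC#C[Si](C(C)C)(C(C)C)C(C)C)C=O | intermediate
8 | (S)-(4-ethynylhept-6-en-1-yn-1-yl)triisopropylsilane | C=CC[C@@H](CC#C[Si](C(C)C)(C(C)C)C(C)C)C#C | intermediate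
9 | (E)-alkenyl(dimethyl)alane from syn methylalumination of 8 | C=CC[C@@H](CC#C[Si](C(C)C)(C(C)C)C(C)C)/C(C)=C/[Al](C)C | intermediate (not isolated)
10 | (S,E)-[4-(1-iodoprop-1-en-2-yl)hept-6-en-1-yn-1-yl]triisopropylsilane | C=CC[C@@H](CC#C[Si](C(C)C)(C(C)C)C(C)C)/C(C)=C/I | intermediate
11 | methyl (R)-lactate | C[C@@H](O)C(=O)OC | starting material
12 | (R)-1-(1-hydroxyethyl)cyclopropan-1-ol | C[C@@H](O)C1(O)CC1 | intermediate
13 | (R)-1-(1-hydroxycyclopropyl)ethyl methanesulfonate | C[C@@H](OS(C)(=O)=O)C1(O)CC1 | intermediate (not isolated)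
14 | (R)-2-methylcyclobutan-1-one | O=C1CC[C@H]1C | intermediate
15 | (1R,2R)-1-ethenyl-2-methylcyclobutan-1-ol | C=C[C@]1(O)CC[C@H]1C | intermediate
16 | (1S,2R)-1-[(1E,4S)-4-[(E)-1-iodoprop-1-en-2-yl]-7-(triisopropylsilyl)hept-1-en-6-yn-1-yl]-2-methylcyclobutan-1-ol | CC(C)[Si](C(C)C)(C(C)C)C#CC[C@@H](/C(C)=C/I)C/C=C/[C@]1(O)CC[C@H]1C | intermediate
17 | (1S,2R)-1-[(1E,4S)-4-[(E)-1-iodoprop-1-en-2-yl]hept-1-en-6-yn-1-yl]-2-methylcyclobutan-1-ol | C#CC[C@@H](/C(C)=C/I)C/C=C/[C@]1(O)CC[C@H]1C | intermediate
18 | (2S,3R)-2-[(1S,4S)-4-[(E)-1-iodoprop-1-en-2-yl]-2-methylidenecyclopentyl]-3-methylcyclopentan-1-one | C=C1C[C@@H](/C(C)=C/I)C[C@H]1[C@H]1C(=O)CC[C@H]1C | intermediate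
19 | lithium enolate of 18 (C2′–O–Li, C2′=C3′) | C=C1C[C@@H](/C(C)=C/I)C[C@H]1[C@H]1C(O[Li])=CC[C@H]1C | intermediate (not isolated)
20 | C3′-(N-tert-butyl-S-phenylsulfilimino) adduct of 18 (new centres unassigned) | C=C1C[C@@H](/C(C)=C/I)C[C@H]1[C@H]1C(=O)C(S(=NC(C)(C)C)c2ccccc2)C[C@H]1C | intermediate (not isolated)
21 | (4R,5S)-5-[(1S,4S)-4-[(E)-1-iodoprop-1-en-2-yl]-2-methylidenecyclopentyl]-4-methylcyclopent-2-en-1-one | C=C1C[C@@H](/C(C)=C/I)C[C@H]1[C@H]1C(=O)C=C[C@H]1C | intermediate
22 | (4R,5S)-5-[(1S,2R,4S)-2-hydroxy-2-(hydroxymethyl)-4-[(E)-1-iodoprop-1-en-2-yl]cyclopentyl]-4-methylcyclopent-2-en-1-one | OC[C@@]1(O)C[C@@H](/C(C)=C/I)C[C@H]1[C@H]1C(=O)C=C[C@H]1C | intermediate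
23 | [(1R,2S,4S)-1-hydroxy-4-[(E)-1-iodoprop-1-en-2-yl]-2-[(1S,5R)-5-methyl-2-oxocyclopent-3-en-1-yl]cyclopentyl]methyl acetate | CC(=O)OC[C@@]1(O)C[C@@H](/C(C)=C/I)C[C@H]1[C@H]1C(=O)C=C[C@H]1C | intermediate
24 | 2-methylbut-3-yn-2-ol | C#CC(C)(C)O | starting material
25 | 2-methylbut-3-yn-2-yl hydroperoxide | C#CC(C)(C)OO | intermediate
26 | 3-[(2-methoxypropan-2-yl)peroxy]-3-methylbut-1-yne | C#CC(C)(C)OOC(C)(C)OC | intermediate
27 | (E)-tributyl[3-[(2-methoxypropan-2-yl)peroxy]-3-methylbut-1-en-1-yl]stannane | CCCC[Sn](CCCC)(CCCC)/C=C/C(C)(C)OOC(C)(C)OC | intermediate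
28 | peroxyketal-protected target (2-methoxypropan-2-yl peroxide of 29) | CC(=O)OC[C@@]1(O)C[C@@H](/C(C)=C/C=C/C(C)(C)OOC(C)(C)OC)C[C@H]1[C@H]1C(=O)C=C[C@H]1C | intermediate
29 | [(1R,2S,4S)-1-hydroxy-4-[(2E,4E)-6-hydroperoxy-6-methylhepta-2,4-dien-2-yl]-2-[(1S,5R)-5-methyl-2-oxocyclopent-3-en-1-yl]cyclopentyl]methyl acetate | CC(=O)OC[C@@]1(O)C[C@@H](/C(C)=C/C=C/C(C)(C)OO)C[C@H]1[C@H]1C(=O)C=C[C@H]1C | target

**Step count**
Total: 20 steps. Longest linear sequence: 14 steps (steps 1–6, 10–15, 19, 20).

**Steps most likely to fail, with fallbacks**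

Step 12. What may go wrong: insufficient facial discrimination in the ring A closure (C2/C4 cis versus trans), attack of the iodoalkene on the activated alkyne in competition with the intended alkene, or migration of the CH2 instead of the CHMe carbon. The fallback separates ring expansion and ring A closure; it sets out from 8 and comes back at 18.
- The carboalumination of step 6 is repeated on 8, but alkenylalane 9 is quenched with N-bromosuccinimide to give the bromoalkene (S,E)-[4-(1-bromoprop-1-en-2-yl)hept-6-en-1-yn-1-yl]triisopropylsilane F1, because a bromoalkene survives the tin radical chemistry below.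
- Cross-metathesis with 15 (as in step 10) should give the bromo analogue of 16, F2, and Bu4NF the bromo enyne F3.
- N-Iodosuccinimide in CH2Cl2 at −40 °C triggers an iodonium-induced semipinacol ring expansion (anti addition across the (E)-alkene, the CHMe carbon migrating with retention), which sets C1′ and C5′ as in the main route and gives the β-iodo ketone F4.
- Bu3SnH/Et3B/air in toluene at −78 °C abstracts the alkyl iodine much faster than the vinylic bromine; the secondary radical at C2 closes ring A by 5-exo-dig cyclisation onto the alkyne through a chair-like transition state and gives the bromo analogue of 18, F5.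
- Copper-catalysed halogen exchange (copper iodide CuI, NaI, trans-N,N′-dimethylcyclohexane-1,2-diamine, dioxane, 110 °C) converts the bromoalkene into the iodoalkene with retention, which is 18.

Step 10. What may go wrong: slow cross-metathesis at the hindered tertiary allylic alcohol, with homodimerisation of the allyl partner and ruthenium-hydride alkene migration. The fallback builds the (E)-alkenyl cyclobutanol by acetylide addition and trans-reduction; it sets out from 10 and comes back at 16.
- Selective oxidative cleavage of the terminal alkene (OsO4 cat., NaIO4, 2,6-lutidine, dioxane/H2O) gives the one-carbon-shorter (R,E)-aldehyde F6.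
- Ohira–Bestmann homologation gives the terminal alkyne F7.
- Its lithium acetylide (LiN(i-Pr)2, THF, −78 °C, CeCl3) adds to ketone 14 anti to the methyl group and gives the propargylic cyclobutanol F8.
- Hydroxyl-directed trans-hydroalumination (NaAlH2(OCH2CH2OMe)2, THF, 0 °C, then aqueous work-up) gives the (E)-allylic alcohol 16.

Step 18. What may go wrong: reductive cleavage of the O–O bond by the tin hydride or a palladium hydride, or loss of regiocontrol in the hydrostannation. The fallback joins the side chain by a Heck reaction with an alkene partner that never meets a hydride; it sets out from 23 and comes back at 28.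
- Photooxygenation of 2-methylbut-2-ene (O2, tetraphenylporphyrin, visible light, CH2Cl2, 0 °C; Schenck ene reaction) gives 2-methylbut-3-en-2-yl hydroperoxide F9, which is separated from its secondary regioisomer.
- 2-Methoxypropene with pyridinium p-toluenesulfonate gives the peroxyketal 3-[(2-methoxypropan-2-yl)peroxy]-3-methylbut-1-ene F10.
- A Heck reaction of 23 with F10 (Pd(OAc)2, Ag2CO3, DMF, rt) bonds the iodoalkene carbon to the terminal alkene carbon; β-hydride elimination can only occur away from the quaternary carbon and should give the (E,E)-diene 28.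

**Further compounds**
F1 | step 12 | (S,E)-[4-(1-bromoprop-1-en-2-yl)hept-6-en-1-yn-1-yl]triisopropylsilane | C=CC[C@@H](CC#C[Si](C(C)C)(C(C)C)C(C)C)/C(C)=C/Br
F2 | step 12 | bromo analogue of 16 | CC(C)[Si](C(C)C)(C(C)C)C#CC[C@@H](/C(C)=C/Br)C/C=C/[C@]1(O)CC[C@H]1C
F3 | step 12 | bromo analogue of 17 | C#CC[C@@H](/C(C)=C/Br)C/C=C/[C@]1(O)CC[C@H]1C
F4 | step 12 | (2R,3R)-2-[(1S,3R)-3-[(E)-1-bromoprop-1-en-2-yl]-1-iodohex-5-yn-1-yl]-3-methylcyclopentan-1-one | C#CC[C@@H](/C(C)=C/Br)C[C@H](I)[C@H]1C(=O)CC[C@H]1C
F5 | step 12 | bromo analogue of 18 | C=C1C[C@@H](/C(C)=C/Br)C[C@H]1[C@H]1C(=O)CC[C@H]1C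
F6 | step 10 | (R,E)-3-(1-iodoprop-1-en-2-yl)-6-(triisopropylsilyl)hex-5-ynal | O=CC[C@@H](CC#C[Si](C(C)C)(C(C)C)C(C)C)/C(C)=C/I
F7 | step 10 | (S,E)-[4-(1-iodoprop-1-en-2-yl)hepta-1,6-diyn-1-yl]triisopropylsilane | C#CC[C@@H](CC#C[Si](C(C)C)(C(C)C)C(C)C)/C(C)=C/I
F8 | step 10 | (1S,2R)-1-[(4S)-4-[(E)-1-iodoprop-1-en-2-yl]-7-(triisopropylsilyl)hepta-1,6-diyn-1-yl]-2-methylcyclobutan-1-ol | CC(C)[Si](C(C)C)(C(C)C)C#CC[C@@H](/C(C)=C/I)CC#C[C@]1(O)CC[C@H]1C
F9 | step 18 | 2-methylbut-3-en-2-yl hydroperoxide | C=CC(C)(C)OO
F10 | step 18 | 3-[(2-methoxypropan-2-yl)peroxy]-3-methylbut-1-ene | C=CC(C)(C)OOC(C)(C)OC
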